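**Strategy**

1. Retrosynthesis first cuts the exocyclic C=CH2 back to a δ-lactone carbonyl, then the lactone O–C(CH3)2 bond together with the oxane C–Br bond (bromolactonization of a prenyl α-hydroxy acid).
2. It then cuts, in one operation, the cyclohexane bond between the ring CH and the CH2 next to CHBr and the C–O bond of the tertiary carbinol. This leads to an acyclic Z-allylic tert-butyl carbonate with a bromochlorohydrin terminus, itself cut at the Z C=C into a nerol-derived aldehyde and an allylated phosphonoacetate.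
3. Forward, the cyclohexane closes first together with a temporary 1,3-dioxolan-2-one, the oxane closes second as a bromo-δ-lactone, and the lactone carbonyl is methylenated last.
4. Enabling feature: in the cyclohexane the CHBr and C(Cl)CH3 carbons carry trans-diequatorial halogens (methyl axial), and the equatorial ring CH is bonded directly to the exocyclic tertiary C–O carbon. The CH–CH2 ring bond and the carbinol C–O bond are therefore the two ends of an anti addition of a bromine-activated CH2 and an oxygen across one Z alkene.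
5. Stereochemistry: both halogen-bearing ring carbons come from catalyst-controlled anti bromochlorination of nerol. The ring CH and the carbinol carbon come from the chair and the anti addition of the key step. The oxane CHBr comes from anti bromolactonization through a chair with the cyclohexyl group equatorial.

Key step: step 9

Assumption: the sense of induction in the bromochlorination is set by the choice of ligand enantiomer; the enantiomer that gives (2S,3S)-2 is used.

**Route**

Step 1
Reactants: 1 nerol
Product: 2 (2S,3S)-2-bromo-3-chloro-3,7-dimethyloct-6-en-1-ol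
Conditions: NBS, ClTi(OiPr)3 (tetravalent titanium), chiral tridentate Schiff-base ligand (20 mol%), hexanes, −20 °C
Reagents that add atoms: N-bromosuccinimide O=C1CCC(=O)N1Br; chlorotitanium triisopropoxide CC(C)O[Ti](Cl)(OC(C)C)OC(C)C
Why: Catalytic enantioselective bromochlorination of an allylic alcohol: the titanium-bound alkoxide steers anti addition to the Z allylic alkene only, bromine going to C2 and titanium-delivered chloride to the tertiary C3, so the ligand enantiomer fixes both halogen-bearing centres as (2S,3S) while the remote trisubstituted alkene is not touched.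

Step 2
Reactants: 2 (2S,3S)-2-bromo-3-chloro-3,7-dimethyloct-6-en-1-ol
Product: 3 tert-butyl{[(2S,3S)-2-bromo-3-chloro-3,7-dimethyloct-6-en-1-yl]oxy}dimethylsilane
Conditions: TBSCl, imidazole, DMF, 0 °C to rt
Reagents that add atoms: tert-butyldimethylsilyl chloride CC(C)(C)[Si](C)(C)Cl
Why: Standard imidazole-mediated silylation of a primary alcohol; it masks the bromohydrin hydroxyl so that the later basic and hydride steps cannot close it onto the CHBr carbon as an epoxide.

Step 3
Reactants: 3 tert-butyl{[(2S,3S)-2-bromo-3-chloro-3,7-dimethyloct-6-en-1-yl]oxy}dimethylsilane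
Product: 5 (4S,5S)-5-bromo-6-[(tert-butyldimethylsilyl)oxy]-4-chloro-4-methylhexanal, via secondary ozonide 4 (not isolated)
Conditions: O3, CH2Cl2, −78 °C; then PPh3, −78 °C to rt
Reagents that add atoms: ozone [O-][O+]=O
Why: Criegee ozonolysis with reductive phosphine work-up cleaves the only alkene to the aldehyde and acetone; silyl ether, secondary bromide and tertiary chloride are inert to ozone at −78 °C.

Step 4
Reactants: 6 methyl 2-[bis(2,2,2-trifluoroethoxy)phosphoryl]acetate; 7 allyl bromide
Product: 8 methyl 2-[bis(2,2,2-trifluoroethoxy)phosphoryl]pent-4-enoate (racemic)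
Conditions: NaH, THF, 0 °C; then 7, 0 °C to rt
Reagents that add atoms: none
Why: C-alkylation of the sodium salt of the phosphonoacetate at a reactive primary allylic bromide, run with the phosphonate in slight excess to hold back double alkylation.

Step 5
Reactants: 5 (4S,5S)-5-bromo-6-[(tert-butyldimethylsilyl)oxy]-4-chloro-4-methylhexanal; 8 methyl 2-[bis(2,2,2-trifluoroethoxy)phosphoryl]pent-4-enoate
Product: 9 methyl (2Z,6S,7S)-7-bromo-8-[(tert-butyldimethylsilyl)oxy]-6-chloro-6-methyl-2-(prop-2-en-1-yl)oct-2-enoate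
Conditions: KN(SiMe3)2, 18-crown-6, THF, −78 °C
Reagents that add atoms: none
Why: Still–Gennari variant of the Horner–Wadsworth–Emmons olefination: with trifluoroethyl phosphonate esters and a crown-ether-separated potassium ion the kinetic adduct eliminates before it equilibrates, which should give the Z enoate (ester cis to the chain), and the stabilized anion is too weakly basic to attack the halides at −78 °C.

Step 6
Reactants: 9 methyl (2Z,6S,7S)-7-bromo-8-[(tert-butyldimethylsilyl)oxy]-6-chloro-6-methyl-2-(prop-2-en-1-yl)oct-2-enoate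
Product: 10 (2Z,6S,7S)-7-bromo-8-[(tert-butyldimethylsilyl)oxy]-6-chloro-6-methyl-2-(prop-2-en-1-yl)oct-2-en-1-ol
Conditions: iBu2AlH (2.5 equiv), CH2Cl2, −78 °C; aqueous potassium sodium tartrate
Reagents that add atoms: none
Why: 1,2-Reduction of the enoate by iBu2AlH at low temperature gives the allylic alcohol with the Z geometry unchanged and leaves silyl ether and alkyl halides alone.

Step 7
Reactants: 10 (2Z,6S,7S)-7-bromo-8-[(tert-butyldimethylsilyl)oxy]-6-chloro-6-methyl-2-(prop-2-en-1-yl)oct-2-en-1-ol
Product: 11 tert-butyl (2Z,6S,7S)-7-bromo-8-[(tert-butyldimethylsilyl)oxy]-6-chloro-6-methyl-2-(prop-2-en-1-yl)oct-2-en-1-yl carbonate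
Conditions: Boc2O, DMAP (10 mol%), MeCN, 0 °C to rt
Reagents that add atoms: di-tert-butyl dicarbonate CC(C)(C)OC(=O)OC(=O)OC(C)(C)C
Why: DMAP-catalysed acylation of the primary allylic alcohol by Boc2O installs the tert-butyl carbonate that later ends the cyclization as an internal oxygen nucleophile.

Step 8
Reactants: 11 tert-butyl (2Z,6S,7S)-7-bromo-8-[(tert-butyldimethylsilyl)oxy]-6-chloro-6-methyl-2-(prop-2-en-1-yl)oct-2-en-1-yl carbonate
Product: 12 tert-butyl (2Z,6S,7S)-7-bromo-6-chloro-8-hydroxy-6-methyl-2-(prop-2-en-1-yl)oct-2-en-1-yl carbonate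
Conditions: HF·pyridine, pyridine, THF, 0 °C to rt
Reagents that add atoms: none
Why: Fluoride-mediated Si–O cleavage under weakly acidic, non-basic conditions frees the primary alcohol without epoxide formation from the bromohydrin and without loss of the tert-butyl carbonate.

Step 9
Reactants: 12 tert-butyl (2Z,6S,7S)-7-bromo-6-chloro-8-hydroxy-6-methyl-2-(prop-2-en-1-yl)oct-2-en-1-yl carbonate
Product: 15 (4S)-4-[(1S,3S,4S)-3-bromo-4-chloro-4-methylcyclohexyl]-4-(prop-2-en-1-yl)-1,3-dioxolan-2-one, via primary triflate 13 (not isolated), via bromonium triflate 14 (not isolated)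
Conditions: Tf2O, 2,6-di-tert-butyl-4-methylpyridine, CH2Cl2, −78 °C; then (CF3)2CHOH, −78 to 0 °C
Reagents that add atoms: none
Why: Proposed new method: the primary triflate 13 cannot ionize unaided, so in the ionizing, non-nucleophilic medium the vicinal bromine displaces it from the back to give bromonium ion 14, which the trisubstituted alkene opens at the unhindered CH2 while the carbonate carbonyl oxygen adds to the developing tertiary cation and the tert-butyl group leaves as 2-methylpropene. The closest known reaction types are the stereospecific solvolytic bromonium-ion polyene cyclization of enantioenriched vicinal bromochlorides, the cation-olefin cyclization of alkenyl sulfonates on solvolysis, and cation capture by a tert-butyl carbonate as in iodocarbonate cyclization. The cyclohexane closes by endo opening of the bromonium ion with the alkene reacting in the 6-exo mode, and the 1,3-dioxolan-2-one closes 5-exo-trig on the same alkene. The ring CH is set by a chair in which C–Br must lie anti to the forming bond and is therefore equatorial, which puts C–Cl equatorial, the methyl axial and the alkenyl carbon equatorial; the carbinol carbon is set by anti addition of carbon and oxygen across the Z alkene before the new exocyclic bond can rotate; the CHBr and C(Cl)CH3 centres pass through unchanged because bromine leaves and re-enters only at the primary carbon. The step needs opening of the bromonium ion at CH2 and not at CHBr, bromine participation ahead of direct alkene displacement of triflate (which would run through the chair with axial bromine and give the other ring-CH configuration), and survival of the tertiary chloride; these should be secured by the neopentyl-like, chlorine-deactivated CHBr carbon whose attack would give a five-membered ring, by the proximity of bromine to the primary carbon, and by the low temperature with the far better leaving group.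

Step 10
Reactants: 15 (4S)-4-[(1S,3S,4S)-3-bromo-4-chloro-4-methylcyclohexyl]-4-(prop-2-en-1-yl)-1,3-dioxolan-2-one; 16 2-methyl-2-butene
Product: 17 (4S)-4-[(1S,3S,4S)-3-bromo-4-chloro-4-methylcyclohexyl]-4-(3-methylbut-2-en-1-yl)-1,3-dioxolan-2-one
Conditions: second-generation Grubbs catalyst RuCl2(=CHPh)(H2IMes)(PCy3) (5 mol%), 16 in large excess, CH2Cl2, 40 °C, sealed vessel
Reagents that add atoms: none
Why: Olefin cross-metathesis of the terminal alkene with excess 2-methyl-2-butene exchanges the CH2 terminus for an isopropylidene group with loss of propene, the usual allyl-to-prenyl conversion; halides and the cyclic carbonate do not interfere with the ruthenium carbene.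

Step 11
Reactants: 17 (4S)-4-[(1S,3S,4S)-3-bromo-4-chloro-4-methylcyclohexyl]-4-(3-methylbut-2-en-1-yl)-1,3-dioxolan-2-one
Product: 18 (2S)-2-[(1S,3S,4S)-3-bromo-4-chloro-4-methylcyclohexyl]-5-methylhex-4-ene-1,2-diol
Conditions: K2CO3 (cat.), MeOH, 0 °C to rt
Reagents that add atoms: none
Why: Base-catalysed transesterification of the cyclic carbonate with methanol releases the primary and tertiary hydroxyls as dimethyl carbonate forms; both ring halides are equatorial and have no antiperiplanar hydrogen, so elimination should not compete.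

Step 12
Reactants: 18 (2S)-2-[(1S,3S,4S)-3-bromo-4-chloro-4-methylcyclohexyl]-5-methylhex-4-ene-1,2-diol
Product: 19 (2S)-2-[(1S,3S,4S)-3-bromo-4-chloro-4-methylcyclohexyl]-2-hydroxy-5-methylhex-4-enal
Conditions: SO3·pyridine, DMSO, iPr2NEt, CH2Cl2, 0 °C
Reagents that add atoms: none
Why: Parikh–Doering oxidation takes the primary alcohol to the aldehyde beside the free tertiary alcohol without the glycol cleavage that iodine-based oxidants can cause with 1,2-diols, and the aldehyde has no alpha hydrogen to epimerize.

Step 13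
Reactants: 19 (2S)-2-[(1S,3S,4S)-3-bromo-4-chloro-4-methylcyclohexyl]-2-hydroxy-5-methylhex-4-enal
Product: 20 (2S)-2-[(1S,3S,4S)-3-bromo-4-chloro-4-methylcyclohexyl]-2-hydroxy-5-methylhex-4-enoic acid
Conditions: NaClO2, NaH2PO4, 2-methyl-2-butene 16 (large excess), t-BuOH/H2O, 0 °C to rt
Reagents that add atoms: sodium chlorite [Na+].[O-]Cl=O
Why: Lindgren–Pinnick oxidation by chlorous acid converts the aldehyde into the acid, and the excess 2-methyl-2-butene consumes the hypochlorous acid by-product before it can add to the prenyl alkene.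

Step 14
Reactants: 20 (2S)-2-[(1S,3S,4S)-3-bromo-4-chloro-4-methylcyclohexyl]-2-hydroxy-5-methylhex-4-enoic acid
Product: 21 (3S,5R)-5-bromo-3-[(1S,3S,4S)-3-bromo-4-chloro-4-methylcyclohexyl]-3-hydroxy-6,6-dimethyloxan-2-one
Conditions: NBS, MeCN, −30 to 0 °C, dark
Reagents that add atoms: N-bromosuccinimide O=C1CCC(=O)N1Br
Why: 6-endo bromolactonization: the carboxyl oxygen opens the bromonium ion of the prenyl alkene at the dimethyl-substituted (Markovnikov) carbon, and the new CHBr centre is set by anti addition through a chair in which bromine is equatorial (anti to the attacking oxygen) and the cyclohexyl group rather than the hydroxyl is equatorial, which places bromine cis to the cyclohexyl group.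

Step 15
Reactants: 21 (3S,5R)-5-bromo-3-[(1S,3S,4S)-3-bromo-4-chloro-4-methylcyclohexyl]-3-hydroxy-6,6-dimethyloxan-2-one
Product: 22 (3S,5R)-5-bromo-3-[(1S,3S,4S)-3-bromo-4-chloro-4-methylcyclohexyl]-6,6-dimethyl-3-[(trimethylsilyl)oxy]oxan-2-one
Conditions: Me3SiOTf, 2,6-lutidine, CH2Cl2, −78 to 0 °C
Reagents that add atoms: trimethylsilyl trifluoromethanesulfonate C[Si](C)(C)OS(=O)(=O)C(F)(F)F
Why: Silylation of the hindered tertiary alcohol with a silyl triflate and a hindered pyridine base, so that the hydroxyl cannot quench the titanium reagent of the next step.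

Step 16
Reactants: 22 (3S,5R)-5-bromo-3-[(1S,3S,4S)-3-bromo-4-chloro-4-methylcyclohexyl]-6,6-dimethyl-3-[(trimethylsilyl)oxy]oxan-2-one
Product: 23 {[(3S,5R)-5-bromo-3-[(1S,3S,4S)-3-bromo-4-chloro-4-methylcyclohexyl]-6,6-dimethyl-2-methylideneoxan-3-yl]oxy}trimethylsilane
Conditions: Cp2TiMe2 (tetravalent titanium, 3 equiv), toluene/THF, 65 °C, dark; filtration through basic alumina
Reagents that add atoms: dimethyltitanocene Cp2TiMe2 C[Ti+2]C.c1cc[cH-]c1.c1cc[cH-]c1
Why: Petasis methylenation: Cp2Ti=CH2, formed by loss of methane on heating, converts the lactone carbonyl into the exocyclic enol ether under non-basic conditions that halides and silyl ether should tolerate, and the double bond cannot move into the ring because the neighbouring carbon is fully substituted.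

Step 17
Reactants: 23 {[(3S,5R)-5-bromo-3-[(1S,3S,4S)-3-bromo-4-chloro-4-methylcyclohexyl]-6,6-dimethyl-2-methylideneoxan-3-yl]oxy}trimethylsilane
Product: 24 (3S,5R)-5-bromo-3-[(1S,3S,4S)-3-bromo-4-chloro-4-methylcyclohexyl]-6,6-dimethyl-2-methylideneoxan-3-ol
Conditions: K2CO3 (0.2 equiv), MeOH, 0 °C
Reagents that add atoms: none
Why: Mild base-catalysed methanolysis of the trimethylsilyl ether frees the tertiary alcohol under acid-free conditions that the exocyclic enol ether requires, and the equatorial halides lack an antiperiplanar hydrogen for elimination.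

**Compound list**

1 | nerol, (2Z)-3,7-dimethylocta-2,6-dien-1-ol | CC(C)=CCC/C(C)=C\CO | starting material
2 | (2S,3S)-2-bromo-3-chloro-3,7-dimethyloct-6-en-1-ol | CC(C)=CCC[C@](C)(Cl)[C@@H](Br)CO | intermediate
3 | tert-butyl{[(2S,3S)-2-bromo-3-chloro-3,7-dimethyloct-6-en-1-yl]oxy}dimethylsilane | CC(C)=CCC[C@](C)(Cl)[C@@H](Br)CO[Si](C)(C)C(C)(C)C | intermediate
4 | secondary ozonide 3-[(3S,4S)-4-bromo-5-[(tert-butyldimethylsilyl)oxy]-3-chloro-3-methylpentyl]-5,5-dimethyl-1,2,4-trioxolane (both epimers at the trioxolane CH; not isolated) | CC1(C)OOC(CC[C@](C)(Cl)[C@@H](Br)CO[Si](C)(C)C(C)(C)C)O1 | intermediate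
5 | (4S,5S)-5-bromo-6-[(tert-butyldimethylsilyl)oxy]-4-chloro-4-methylhexanal | O=CCC[C@](C)(Cl)[C@@H](Br)CO[Si](C)(C)C(C)(C)C | intermediate
6 | methyl 2-[bis(2,2,2-trifluoroethoxy)phosphoryl]acetate | COC(=O)CP(=O)(OCC(F)(F)F)OCC(F)(F)F | starting material
7 | allyl bromide (3-bromoprop-1-ene) | C=CCBr | starting material
8 | methyl 2-[bis(2,2,2-trifluoroethoxy)phosphoryl]pent-4-enoate (racemic) | COC(=O)C(CC=C)P(=O)(OCC(F)(F)F)OCC(F)(F)F | intermediate
9 | methyl (2Z,6S,7S)-7-bromo-8-[(tert-butyldimethylsilyl)oxy]-6-chloro-6-methyl-2-(prop-2-en-1-yl)oct-2-enoate | COC(=O)/C(CC=C)=C\CC[C@](C)(Cl)[C@@H](Br)CO[Si](C)(C)C(C)(C)C | intermediate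
10 | (2Z,6S,7S)-7-bromo-8-[(tert-butyldimethylsilyl)oxy]-6-chloro-6-methyl-2-(prop-2-en-1-yl)oct-2-en-1-ol | OC/C(CC=C)=C\CC[C@](C)(Cl)[C@@H](Br)CO[Si](C)(C)C(C)(C)C | intermediate
11 | tert-butyl (2Z,6S,7S)-7-bromo-8-[(tert-butyldimethylsilyl)oxy]-6-chloro-6-methyl-2-(prop-2-en-1-yl)oct-2-en-1-yl carbonate | CC(C)(C)OC(=O)OC/C(CC=C)=C\CC[C@](C)(Cl)[C@@H](Br)CO[Si](C)(C)C(C)(C)C | intermediate
12 | tert-butyl (2Z,6S,7S)-7-bromo-6-chloro-8-hydroxy-6-methyl-2-(prop-2-en-1-yl)oct-2-en-1-yl carbonate | CC(C)(C)OC(=O)OC/C(CC=C)=C\CC[C@](C)(Cl)[C@@H](Br)CO | intermediate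
13 | primary triflate of 12: tert-butyl (2Z,6S,7S)-7-bromo-6-chloro-6-methyl-2-(prop-2-en-1-yl)-8-[(trifluoromethanesulfonyl)oxy]oct-2-en-1-yl carbonate (not isolated) | CC(C)(C)OC(=O)OC/C(CC=C)=C\CC[C@](C)(Cl)[C@@H](Br)COS(=O)(=O)C(F)(F)F | intermediate
14 | bromonium (bromiranium) triflate from 13: bromine bridges C7 and C8 of the chain, C7 and C6 configurations unchanged (not isolated) | CC(C)(C)OC(=O)OC/C(CC=C)=C\CC[C@](C)(Cl)[C@@H]1C[Br+]1.[O-]S(=O)(=O)C(F)(F)F | intermediate
15 | (4S)-4-[(1S,3S,4S)-3-bromo-4-chloro-4-methylcyclohexyl]-4-(prop-2-en-1-yl)-1,3-dioxolan-2-one | C=CC[C@]1(OC(=O)OC1)[C@H]2CC[C@](C)(Cl)[C@@H](Br)C2 | intermediate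
16 | 2-methyl-2-butene | CC=C(C)C | starting material
17 | (4S)-4-[(1S,3S,4S)-3-bromo-4-chloro-4-methylcyclohexyl]-4-(3-methylbut-2-en-1-yl)-1,3-dioxolan-2-one | CC(C)=CC[C@]1(OC(=O)OC1)[C@H]2CC[C@](C)(Cl)[C@@H](Br)C2 | intermediate
18 | (2S)-2-[(1S,3S,4S)-3-bromo-4-chloro-4-methylcyclohexyl]-5-methylhex-4-ene-1,2-diol | CC(C)=CC[C@](CO)(O)[C@H]1CC[C@](C)(Cl)[C@@H](Br)C1 | intermediate
19 | (2S)-2-[(1S,3S,4S)-3-bromo-4-chloro-4-methylcyclohexyl]-2-hydroxy-5-methylhex-4-enal | CC(C)=CC[C@](C=O)(O)[C@H]1CC[C@](C)(Cl)[C@@H](Br)C1 | intermediate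
20 | (2S)-2-[(1S,3S,4S)-3-bromo-4-chloro-4-methylcyclohexyl]-2-hydroxy-5-methylhex-4-enoic acid | CC(C)=CC[C@](C(=O)O)(O)[C@H]1CC[C@](C)(Cl)[C@@H](Br)C1 | intermediate
21 | (3S,5R)-5-bromo-3-[(1S,3S,4S)-3-bromo-4-chloro-4-methylcyclohexyl]-3-hydroxy-6,6-dimethyloxan-2-one | O=C1OC(C)(C)[C@H](Br)C[C@]1(O)[C@H]1CC[C@](C)(Cl)[C@@H](Br)C1 | intermediate
22 | (3S,5R)-5-bromo-3-[(1S,3S,4S)-3-bromo-4-chloro-4-methylcyclohexyl]-6,6-dimethyl-3-[(trimethylsilyl)oxy]oxan-2-one | O=C1OC(C)(C)[C@H](Br)C[C@]1(O[Si](C)(C)C)[C@H]1CC[C@](C)(Cl)[C@@H](Br)C1 | intermediate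
23 | {[(3S,5R)-5-bromo-3-[(1S,3S,4S)-3-bromo-4-chloro-4-methylcyclohexyl]-6,6-dimethyl-2-methylideneoxan-3-yl]oxy}trimethylsilane | C=C1OC(C)(C)[C@H](Br)C[C@]1(O[Si](C)(C)C)[C@H]1CC[C@](C)(Cl)[C@@H](Br)C1 | intermediate
24 | (3S,5R)-5-bromo-3-[(1S,3S,4S)-3-bromo-4-chloro-4-methylcyclohexyl]-6,6-dimethyl-2-methylideneoxan-3-ol (CNP0106480.2) | C=C1OC(C)(C)[C@H](Br)C[C@]1(O)[C@H]1CC[C@](C)(Cl)[C@@H](Br)C1 | target

**Step count and risks**

Total: 17 steps. Longest linear sequence: 16 steps (nerol 1 to 24 through steps 1–3 and 5–17); step 4 prepares the phosphonate on a side branch.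

Steps most likely to fail:

Step 9 (the proposed new method). Triflate 13 may ionize without bromine participation, by direct attack of the alkene through the chair with axial bromine. Bromonium ion 14 may be opened at the CHBr carbon. The tertiary chloride may ionize with bromine assistance in the fluorinated alcohol. Each would erode the configuration of the ring CH relative to the halogens.

The fallback uses known chemistry only and builds the ring first and the halogens last. It cannot branch from an intermediate, because every compound before 15 already carries the acyclic bromochloride. It therefore sets out at the level of nerol 1, which it replaces by commercial (S)-limonene F1, and comes back to the route at 15.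

- Metalation of the isopropenyl methyl group (n-BuLi, TMEDA), borylation with B(OMe)3 and oxidation with H2O2/NaOH should give 2-[(1S)-4-methylcyclohex-3-en-1-yl]prop-2-en-1-ol F2.
- Sharpless asymmetric epoxidation (Ti(OiPr)4 of tetravalent titanium, the diethyl tartrate enantiomer that leads to the (2S)-epoxide, t-BuOOH, molecular sieves) should give, under reagent control, [(2S)-2-[(1S)-4-methylcyclohex-3-en-1-yl]oxiran-2-yl]methanol F3.
- Opening of the epoxide CH2 by vinylmagnesium bromide with catalytic CuI should give (2S)-2-[(1S)-4-methylcyclohex-3-en-1-yl]pent-4-ene-1,2-diol F4.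
- 1,1'-Carbonyldiimidazole should close F4 to the halogen-free dioxolanone (4S)-4-[(1S)-4-methylcyclohex-3-en-1-yl]-4-(prop-2-en-1-yl)-1,3-dioxolan-2-one F5.

The halogens then follow by neighbouring-group chemistry rather than by direct BrCl addition, which is expected to add trans-diaxially from the wrong face.

- A Jacobsen epoxidation of the ring alkene with the MnCl(salen) catalyst of trivalent manganese (enantiomer chosen so that oxygen enters trans to the side chain) should give the ring epoxide (4S)-4-[(1R,3S,6S)-6-methyl-7-oxabicyclo[4.1.0]heptan-3-yl]-4-(prop-2-en-1-yl)-1,3-dioxolan-2-one F6.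
- HBr should open it trans-diaxially at the tertiary carbon to the bromohydrin (4S)-4-[(1S,3R,4R)-4-bromo-3-hydroxy-4-methylcyclohexyl]-4-(prop-2-en-1-yl)-1,3-dioxolan-2-one F7.
- Activation of the secondary hydroxyl (PPh3, N-chlorosuccinimide) should let the antiperiplanar bromine expel it. Chloride should then open the resulting bromonium ion, which lies cis to the side chain, at the tertiary carbon to give 15.

The weak point of this fallback is the site at which chloride opens that ion; opening at the secondary carbon would divert material.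

Step 14. Facial selectivity may be poor, since the lactone carbonyl removes one syn-axial contact and the hydroxyl may prefer the carbonyl plane, so the chair with equatorial cyclohexyl is not strongly favoured. 5-exo lactonization or 5-endo ether formation by the tertiary hydroxyl may also compete.

The fallback sets out from 20 and comes back at 21. It replaces substrate-controlled bromonium chemistry by a reagent-controlled epoxide and a substitution with inversion.

- Shi epoxidation of the prenyl alkene (the fructose-derived ketone catalyst enantiomer that leads to the (S)-epoxide, KHSO5, K2CO3 buffer) should give (2S)-2-[(1S,3S,4S)-3-bromo-4-chloro-4-methylcyclohexyl]-3-[(2S)-3,3-dimethyloxiran-2-yl]-2-hydroxypropanoic acid F8.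
- Catalytic camphorsulfonic acid should close F8 6-endo at the tertiary epoxide carbon to (3S,5S)-3-[(1S,3S,4S)-3-bromo-4-chloro-4-methylcyclohexyl]-3,5-dihydroxy-6,6-dimethyloxan-2-one F9.
- The secondary hydroxyl alone should be sulfonylated (ClCH2SO2Cl, pyridine) to (3S,5S)-5-[(1S,3S,4S)-3-bromo-4-chloro-4-methylcyclohexyl]-5-hydroxy-2,2-dimethyl-6-oxooxan-3-yl chloromethanesulfonate F10.
- LiBr should displace the sulfonate with inversion to give 21.

Step 16. Methylenation of the hindered, fully alpha-substituted lactone may stay incomplete at temperatures the halides tolerate. Prolonged heating may cause loss of HCl or halogen interchange in the vicinal bromochloride. The enol ether may hydrate on work-up.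

The fallback sets out from 22 and comes back at 23.

- Addition of MeLi in THF at −78 °C should stop at the methyl lactol (3S,5R)-5-bromo-3-[(1S,3S,4S)-3-bromo-4-chloro-4-methylcyclohexyl]-2,6,6-trimethyl-3-[(trimethylsilyl)oxy]oxan-2-ol F11 (anomer mixture).
- Dehydration with (CF3CO)2O, pyridine and DMAP at 0 °C should give 23; elimination can only run toward the methyl group because the ring neighbour is fully substituted.

**Further compounds**

F1 | step 9 | (S)-limonene, (4S)-1-methyl-4-(prop-1-en-2-yl)cyclohex-1-ene | CC(=C)[C@H]1CCC(C)=CC1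
F2 | step 9 | 2-[(1S)-4-methylcyclohex-3-en-1-yl]prop-2-en-1-ol | OCC(=C)[C@H]1CCC(C)=CC1
F3 | step 9 | [(2S)-2-[(1S)-4-methylcyclohex-3-en-1-yl]oxiran-2-yl]methanol | OC[C@]1(CO1)[C@H]2CCC(C)=CC2
F4 | step 9 | (2S)-2-[(1S)-4-methylcyclohex-3-en-1-yl]pent-4-ene-1,2-diol | C=CC[C@](CO)(O)[C@H]1CCC(C)=CC1
F5 | step 9 | (4S)-4-[(1S)-4-methylcyclohex-3-en-1-yl]-4-(prop-2-en-1-yl)-1,3-dioxolan-2-one | C=CC[C@]1(OC(=O)OC1)[C@H]2CCC(C)=CC2
F6 | step 9 | (4S)-4-[(1R,3S,6S)-6-methyl-7-oxabicyclo[4.1.0]heptan-3-yl]-4-(prop-2-en-1-yl)-1,3-dioxolan-2-one | C=CC[C@]1(OC(=O)OC1)[C@H]2CC[C@]3(C)O[C@@H]3C2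
F7 | step 9 | (4S)-4-[(1S,3R,4R)-4-bromo-3-hydroxy-4-methylcyclohexyl]-4-(prop-2-en-1-yl)-1,3-dioxolan-2-one | C=CC[C@]1(OC(=O)OC1)[C@H]2CC[C@@](C)(Br)[C@H](O)C2
F8 | step 14 | (2S)-2-[(1S,3S,4S)-3-bromo-4-chloro-4-methylcyclohexyl]-3-[(2S)-3,3-dimethyloxiran-2-yl]-2-hydroxypropanoic acid | CC1(C)O[C@H]1C[C@](C(=O)O)(O)[C@H]1CC[C@](C)(Cl)[C@@H](Br)C1
F9 | step 14 | (3S,5S)-3-[(1S,3S,4S)-3-bromo-4-chloro-4-methylcyclohexyl]-3,5-dihydroxy-6,6-dimethyloxan-2-one | O=C1OC(C)(C)[C@@H](O)C[C@]1(O)[C@H]1CC[C@](C)(Cl)[C@@H](Br)C1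
F10 | step 14 | (3S,5S)-5-[(1S,3S,4S)-3-bromo-4-chloro-4-methylcyclohexyl]-5-hydroxy-2,2-dimethyl-6-oxooxan-3-yl chloromethanesulfonate | O=C1OC(C)(C)[C@@H](OS(=O)(=O)CCl)C[C@]1(O)[C@H]1CC[C@](C)(Cl)[C@@H](Br)C1
F11 | step 16 | (3S,5R)-5-bromo-3-[(1S,3S,4S)-3-bromo-4-chloro-4-methylcyclohexyl]-2,6,6-trimethyl-3-[(trimethylsilyl)oxy]oxan-2-ol (anomer mixture) | CC1(O)OC(C)(C)[C@H](Br)C[C@]1(O[Si](C)(C)C)[C@H]1CC[C@](C)(Cl)[C@@H](Br)C1
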